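- The closed, stirred vessel held substrate in the first phase and reagent in the second phase, and the question was whether more reagent pays at the asked time.

in all of them: substrate 26 mM

| charge | reagent in the second phase | remark | time | volume of the second phase over the first |
|---|---|---|---|---|
| elm | 38 mM | run made earlier |  |  |
| larch | 60 mM | run made earlier |  |  |
| flask | 27.3 mM |  | 20 h | 1.0 |

| run | time / h | target / % | substrate / % |
|---|---|---|---|
| elm | 2.00 | 3.9 | 85.6 |
| elm | 4.00 | 9.6 | 73.0 |
| elm | 6.00 | 13.4 | 63.9 |
| elm | 8.00 | 15.3 | 60.2 |
| elm | 10.0 | 16.8 | 54.9 |
| elm | 12.0 | 16.1 | 53.2 |
| larch | 2.00 | 8.1 | 82.1 |
| larch | 4.00 | 11.9 | 66.3 |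
| larch | 6.00 | 16.4 | 56.9 |
| larch | 8.00 | 18.6 | 49.7 |
| larch | 10.0 | 15.6 | 47.0 |
| larch | 12.0 | 16.9 | 43.0 |

(each reading ± 1 percentage point)

- in the second phase: reagent in the second phase; everything else is in the first
- charges count per volume of the first phase; a concentration in a rate is the amount of a species over the volume of its own phase; every rate counts per litre of the first phase
- the earlier runs were read with a standard deviation of 1 percentage point
- the earlier runs hold the two phases in the same ratio of volumes as the flask asked about

- Thursday's: doubling the transfer coefficient of the reagent in the second phase, all else as stated
- Sunday's: doubling the amount of reagent in the second phase, all else as stated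

- amount of target at 20 h, in percent of the substrate charged
- the change that raises the amount of target at 20 h, in percent of the substrate charged most ("none" if none brings more than 2 percentage points) (Thursday's / Sunday's / none)
- amount of target at 20 h, in percent of the substrate charged, after Sunday's

- I turned the question round: what would the runs have to show for Sunday's to gain more than 2 percentage points?
- At 12.0 h, larch against elm gave 0.106 for the logarithm of the target ratio over the logarithm of the charge ratio. I called this the late order, an apparent reaction order.
- Elm's target read 16.8% at 10.0 h and 16.1% at 12.0 h. I took that level to hold until 20 h, so scaling by the late order put this flask at 15.5%.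
- On that scaling, with all else held, a doubling multiplied target by two to the power of the late order. Sunday's therefore needed an order above 0.175.
- The scatter of the readings moves the late order by about 0.192, more than the gap to that threshold, so my call was a lean.
- I still committed: 15.5% in this flask, 16.7% after Sunday's, and "none" as the best change. The runs never varied transfer, and I put Thursday's under the margin too.
- The forecast, unlike my reckoning, gave 13.5%, chose Sunday's with 15.6% after it, and said of faster transfer that “target peaks earlier and decays”.
- This flask gave 14.6%. Sunday's moved it by −1.3 points to 13.3%, Thursday's moved it by −0.16 points, and the answer was none.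

    reagent in the reaction phase ⇌ reagent in the second phase, rate k1*([reagent in the reaction phase] - [reagent in the second phase]/K1) per volume of the first phase (partition coefficient = 0.320, kL = 0.110 h⁻¹)
    substrate + reagent in the reaction phase ⇌ target (K = 54.0 M⁻¹, k = 2.60 M⁻¹ h⁻¹)
    reagent in the reaction phase + target → over-reacted product (k = 5.90 M⁻¹ h⁻¹)
    substrate ⇌ dormant form (K = 0.250, k = 0.0990 h⁻¹)

- On this flask the late order came out at −0.138, so the doubling lost target where I had reckoned a small gain. At the time of elm's last reading, without the scatter, elm stood at 16.3% against 14.7% with this flask's charge of reagent in the second phase, which gave an order of 0.315. At 20.0 h this flask made target at 0.838 of the rate it used it up, each step taken net, so target was falling. By then over-reacted product stood at 17.9%, more than target at 14.6%.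

Readings and results are simulated from invented constants, noise included.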